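**Plan**
- Retrosynthesis: the C7–aryl and C1–C2 bonds of the bicyclo[3.2.1]octan-8-one are cut together (aryl conjugate addition, then enolate aldol). This gives boronic acid 14 and the monocyclic 2-methoxycyclopentenone aldehyde 13. Next cuts: C5–allyl and C6–CH3 (conjugate addition/enolate allylation), then C4–C5 (vinyl anion + epoxide).
- Enabling feature: C7 is β to the C8 ketone through the methoxy bridgehead C1, and the C2 carbinol sits on that same C1. Ring C1–C7–C6–C5–C8 is therefore a 2-methoxycyclopent-2-enone (C1=C7), and ring C1–C2–C3–C4–C5–C8 is the aldol of its C1 enolate with a C2 aldehyde tethered at C5.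
- Forward: the five-membered ring is bought, the side chain is joined, C6 and C5 are substituted, C1 is oxygenated, and the six-membered ring (hence the bicycle) closes in the key step.
- Stereochemistry: C3 is bought ((S)-glycidyl ether); C6 is set by ligand-controlled copper catalysis; C5, then C7, C1 and C2 (these three in one event) follow by substrate control.

Key step: step 9

Remark: locants C1–C8 are those of the bicyclo[3.2.1]octan-8-one name of 16 and are used for the corresponding atoms of all precursors; 1, 2 and 14 are taken as catalogue compounds.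

**Step 1**
Reactants: 1 6-bromo-1,4-dioxaspiro[4.4]non-6-ene; 2 (2S)-2-{[(4-methoxyphenyl)methoxy]methyl}oxirane
Product: 4 (2S)-1-(1,4-dioxaspiro[4.4]non-6-en-6-yl)-3-[(4-methoxyphenyl)methoxy]propan-2-ol, via vinyllithium 3 (not isolated)
Conditions: n-BuLi, THF, −78 °C; then 2, BF3·OEt2, −78 °C; H2O
Reagents that add atoms: none
Why: Bromine–lithium exchange gives the α-ketovinyl anion equivalent 3, which opens the BF3-activated terminal epoxide at its CH2 carbon (SN2 organolithium/BF3 epoxide opening), so the purchased stereocentre is untouched and becomes C3.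

**Step 2**
Reactants: 4
Product: 5 6-[(2S)-2-methoxy-3-[(4-methoxyphenyl)methoxy]propyl]-1,4-dioxaspiro[4.4]non-6-ene
Conditions: NaH, MeI, THF, 0 °C to rt
Reagents that add atoms: iodomethane, CI
Why: Williamson etherification of the secondary alkoxide; the allylic ketal and the PMB ether are inert to base and no stereocentre is touched.

**Step 3**
Reactants: 5
Product: 6 2-[(2S)-2-methoxy-3-[(4-methoxyphenyl)methoxy]propyl]cyclopent-2-en-1-one
Conditions: oxalic acid, THF/H2O, rt
Reagents that add atoms: water, O
Why: Mild acid hydrolysis of the allylic ethylene ketal releases the 2-substituted cyclopentenone while the PMB and methyl ethers survive.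

**Step 4**
Reactants: 6
Product: 8 (2R,3R)-2-[(2S)-2-methoxy-3-[(4-methoxyphenyl)methoxy]propyl]-3-methyl-2-(prop-2-en-1-yl)cyclopentan-1-one, via magnesium enolate 7 (not isolated)
Conditions: MeMgBr, Cu(OTf)2 (cat.), chiral imidazolinium chloride (NHC precursor, cat., enantiomer giving 3R), Et2O, −30 to 0 °C; then allyl iodide, DMPU, −30 °C to rt
Reagents that add atoms: methylmagnesium bromide, C[Mg]Br; allyl iodide, C=CCI
Why: Copper-catalysed asymmetric conjugate addition of a Grignard reagent to an α-substituted cyclic enone sets C6 under ligand control, and the regiodefined tetrasubstituted enolate 7 is C-allylated anti to the adjacent methyl group, which places allyl trans to methyl at the quaternary C5.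

**Step 5**
Reactants: 8
Product: 10 (4R,5R)-2-hydroxy-5-[(2S)-2-methoxy-3-[(4-methoxyphenyl)methoxy]propyl]-4-methyl-5-(prop-2-en-1-yl)cyclopent-2-en-1-one, via α-hydroperoxy ketone 9 (not isolated)
Conditions: KOtBu, O2 (1 atm), t-BuOH/DME, 0 °C to rt; then aq. HCl
Reagents that add atoms: dioxygen, O=O
Why: Base-mediated autoxidation of a ketone with a single enolisable α-carbon (C1; C5 is quaternary): the potassium enolate takes up O2 to give hydroperoxide 9, which loses water to the 1,2-dione, and this enolises only toward C7 to one diosphenol, while C6 is never α to a carbonyl and keeps its configuration.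

**Step 6**
Reactants: 10
Product: 11 (4R,5R)-2-methoxy-5-[(2S)-2-methoxy-3-[(4-methoxyphenyl)methoxy]propyl]-4-methyl-5-(prop-2-en-1-yl)cyclopent-2-en-1-one
Conditions: Me2SO4, K2CO3, acetone, reflux
Reagents that add atoms: dimethyl sulfate, COS(=O)(=O)OC
Why: O-Methylation of the acidic diosphenol with a hard alkylating agent gives the C1 methyl enol ether, regiochemically unambiguous because C5 is quaternary.

**Step 7**
Reactants: 11
Product: 12 (4R,5R)-5-[(2S)-3-hydroxy-2-methoxypropyl]-2-methoxy-4-methyl-5-(prop-2-en-1-yl)cyclopent-2-en-1-one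
Conditions: DDQ, CH2Cl2/pH 7 buffer, 0 °C to rt
Reagents that add atoms: none
Why: Oxidative PMB cleavage (benzylic hydride abstraction by DDQ, hydrolysis of the oxocarbenium ion) leaves the terminal alkene, the methyl ethers and the methoxy enone untouched.

**Step 8**
Reactants: 12
Product: 13 (2S)-2-methoxy-3-[(1R,5R)-3-methoxy-5-methyl-2-oxo-1-(prop-2-en-1-yl)cyclopent-3-en-1-yl]propanal
Conditions: Dess–Martin periodinane, pyridine, CH2Cl2, 0 °C to rt; used at once
Reagents that add atoms: none
Why: Buffered Dess–Martin oxidation of the primary alcohol gives the α-methoxy aldehyde without epimerising C3 and without touching the enone or the alkene.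

**Step 9**
Reactants: 13; 14 (3,4,5-trimethoxyphenyl)boronic acid
Product: 16 (1S,2S,3S,5R,6R,7S)-2-hydroxy-1,3-dimethoxy-6-methyl-5-(prop-2-en-1-yl)-7-(3,4,5-trimethoxyphenyl)bicyclo[3.2.1]octan-8-one, via rhodium enolate 15 (not isolated)
Conditions: [Rh(cod)OH]2 (cat.), 1,4-dioxane, H2O (5 equiv), 50 °C
Reagents that add atoms: none
Why: Proposed new method: transmetallation of 14 to the hydroxorhodium catalyst gives an arylrhodium species that inserts the C1=C7 enone bond of 13 syn, aryl to the β-carbon C7 and rhodium to the methoxy-bearing C1, and the resulting O-bound (oxa-π-allyl) rhodium enolate 15 adds to the tethered aldehyde before it is protonated; hydrolysis of the rhodium aldolate returns Rh–OH. The closest known reaction type is the rhodium-catalysed arylboronic acid conjugate addition–aldol cyclisation of enones tethered to ketones, extended here to a cyclic 2-alkoxy enone (diosphenol ether) whose α-carbon becomes a fully substituted bridgehead. The six-membered ring C1–C2–C3–C4–C5–C8 closes by a 6-(enolendo)-exo-trig aldol across the α and α′ carbons of the cyclopentanone, which turns the monocycle into the bicyclo[3.2.1]octan-8-one. C7 is set by insertion on the ring face anti to the adjacent C6 methyl group; C1 is fixed because the tether on the quaternary C5 can reach the enolate only from its own face (also anti to the new aryl group); C2 follows from a closed, rhodium-bridged Zimmerman–Traxler transition state in a chair-like forming ring, which holds the aldehyde oxygen next to the enolate oxygen (hydroxyl on the side of the C8 carbonyl) with the C3 methoxy group equatorial. The step needs 1,4- over 1,2-chemoselectivity (arylrhodium–diene complexes are expected to insert enones faster than they add to aliphatic aldehydes) and aldol over protonation of 15 (little water, intramolecular capture), and it needs the α-methoxy enone to stay a competent acceptor, which is argued from the carbonyl-directed regiochemistry of the insertion and from known rhodium-catalysed additions to α-heteroatom-substituted acceptors such as α-acylaminoacrylates.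

**Compound list**
1 | 6-bromo-1,4-dioxaspiro[4.4]non-6-ene | BrC1=CCCC12OCCO2 | starting material
2 | (2S)-2-{[(4-methoxyphenyl)methoxy]methyl}oxirane | COc1ccc(COC[C@@H]2CO2)cc1 | starting material
3 | (1,4-dioxaspiro[4.4]non-6-en-6-yl)lithium | [Li]C1=CCCC12OCCO2 | intermediate
4 | (2S)-1-(1,4-dioxaspiro[4.4]non-6-en-6-yl)-3-[(4-methoxyphenyl)methoxy]propan-2-ol | COc1ccc(COC[C@@H](O)CC2=CCCC23OCCO3)cc1 | intermediate
5 | 6-[(2S)-2-methoxy-3-[(4-methoxyphenyl)methoxy]propyl]-1,4-dioxaspiro[4.4]non-6-ene | COc1ccc(COC[C@@H](OC)CC2=CCCC23OCCO3)cc1 | intermediate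
6 | 2-[(2S)-2-methoxy-3-[(4-methoxyphenyl)methoxy]propyl]cyclopent-2-en-1-one | COc1ccc(COC[C@@H](OC)CC2=CCCC2=O)cc1 | intermediate
7 | bromomagnesium (3R)-2-[(2S)-2-methoxy-3-[(4-methoxyphenyl)methoxy]propyl]-3-methylcyclopent-1-en-1-olate | Br[Mg]OC1=C(C[C@H](OC)COCc2ccc(OC)cc2)[C@H](C)CC1 | intermediate
8 | (2R,3R)-2-[(2S)-2-methoxy-3-[(4-methoxyphenyl)methoxy]propyl]-3-methyl-2-(prop-2-en-1-yl)cyclopentan-1-one | C=CC[C@]1(C[C@H](OC)COCc2ccc(OC)cc2)C(=O)CC[C@H]1C | intermediate
9 | (2R,3R)-5-hydroperoxy-2-[(2S)-2-methoxy-3-[(4-methoxyphenyl)methoxy]propyl]-3-methyl-2-(prop-2-en-1-yl)cyclopentan-1-one (configuration at the hydroperoxy carbon immaterial) | C=CC[C@]1(C[C@H](OC)COCc2ccc(OC)cc2)C(=O)C(OO)C[C@H]1C | intermediate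
10 | (4R,5R)-2-hydroxy-5-[(2S)-2-methoxy-3-[(4-methoxyphenyl)methoxy]propyl]-4-methyl-5-(prop-2-en-1-yl)cyclopent-2-en-1-one | C=CC[C@]1(C[C@H](OC)COCc2ccc(OC)cc2)C(=O)C(O)=C[C@H]1C | intermediate
11 | (4R,5R)-2-methoxy-5-[(2S)-2-methoxy-3-[(4-methoxyphenyl)methoxy]propyl]-4-methyl-5-(prop-2-en-1-yl)cyclopent-2-en-1-one | C=CC[C@]1(C[C@H](OC)COCc2ccc(OC)cc2)C(=O)C(OC)=C[C@H]1C | intermediate
12 | (4R,5R)-5-[(2S)-3-hydroxy-2-methoxypropyl]-2-methoxy-4-methyl-5-(prop-2-en-1-yl)cyclopent-2-en-1-one | C=CC[C@]1(C[C@H](OC)CO)C(=O)C(OC)=C[C@H]1C | intermediate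
13 | (2S)-2-methoxy-3-[(1R,5R)-3-methoxy-5-methyl-2-oxo-1-(prop-2-en-1-yl)cyclopent-3-en-1-yl]propanal | C=CC[C@]1(C[C@H](OC)C=O)C(=O)C(OC)=C[C@H]1C | intermediate
14 | (3,4,5-trimethoxyphenyl)boronic acid | COc1cc(B(O)O)cc(OC)c1OC | starting material
15 | (cycloocta-1,5-diene)rhodium O-enolate of the C7-aryl adduct of 13 (monovalent rhodium; diene ligand not drawn) | C=CC[C@]1(C[C@H](OC)C=O)C(O[Rh])=C(OC)[C@H](c2cc(OC)c(OC)c(OC)c2)[C@H]1C | intermediate
16 | (1S,2S,3S,5R,6R,7S)-2-hydroxy-1,3-dimethoxy-6-methyl-5-(prop-2-en-1-yl)-7-(3,4,5-trimethoxyphenyl)bicyclo[3.2.1]octan-8-one | C=CC[C@]12C[C@H](OC)[C@H](O)[C@](OC)(C1=O)[C@H](c1cc(OC)c(OC)c(OC)c1)[C@H]2C | target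

**Count and risks**
Total steps: 9. Longest linear sequence: 9 steps (from 1 or 2 to 16).

Steps most likely to fail:

1. Step 9. The arylrhodium species may add to the aldehyde carbonyl instead of inserting the electron-rich, α-substituted C1=C7 bond; the rhodium enolate may be protonated before the ring closes; the α-methoxy aldehyde may epimerise at C3 under the basic conditions. The fallback moves the arylation to a plain enone, before the C1 oxygen is installed, and runs the aldol as a separate step. It sets out from 8 and comes back at 16. Dehydrogenation of 8 with IBX (DMSO, 65 °C) should give the (4R,5R)-4-methyl-5,5-disubstituted cyclopent-2-en-1-one F1. Rhodium-catalysed 1,4-addition of 14 ([Rh(cod)OH]2, dioxane/H2O), anti to the methyl group, should give the trans 4-aryl-3-methyl ketone F2. Its only enolisable position is hydroxylated (KHMDS, then 2-(phenylsulfonyl)-3-phenyloxaziridine) to the α-hydroxy ketone F3. Methylation (MeI, Ag2O) gives the α-methoxy ketone F4. DDQ then gives the primary alcohol F5, and Dess–Martin oxidation the keto aldehyde F6. A chelating soft-enolisation aldol (MgBr2·OEt2, i-Pr2NEt, CH2Cl2) closes the six-membered ring; the C1 configuration of F3–F6 is immaterial because C1 is planarised again, and the product is 16.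

2. Step 4. Face selection in the methyl transfer to the α-substituted enone may be incomplete, and the hindered magnesium enolate may undergo O-allylation or proton transfer instead of C-allylation. The fallback gives up catalyst control and uses the bought C3 centre to separate diastereomers. It sets out from 6 and comes back at 8. Me2CuLi with TMSCl (THF, −78 °C) gives the trimethylsilyl enol ether F7 as both C6 epimers. MeLi regenerates the regiodefined lithium enolate, and allyl bromide (THF/HMPA) alkylates it anti to the methyl group. This gives 8 together with its C5,C6-bis-epimer F8; the two are diastereomers and are separated by chromatography.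

3. Step 5. The diosphenolate may be over-oxidised by O2 (oxidative C1–C8 cleavage), and allylic autoxidation may compete. The fallback replaces autoxidation by electrophilic oxygen transfer followed by alcohol oxidation. It sets out from 8 and comes back at 10. KHMDS, then 2-(phenylsulfonyl)-3-phenyloxaziridine (THF, −78 °C), gives the α-hydroxy ketone F9. Oxidation with Cu(OAc)2 in MeOH under air (or Dess–Martin periodinane) gives the 1,2-dione, which enolises to 10.

**Further compounds**
F1 | step 9 | (4R,5R)-5-[(2S)-2-methoxy-3-[(4-methoxyphenyl)methoxy]propyl]-4-methyl-5-(prop-2-en-1-yl)cyclopent-2-en-1-one | C=CC[C@]1(C[C@H](OC)COCc2ccc(OC)cc2)C(=O)C=C[C@H]1C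
F2 | step 9 | (2R,3R,4S)-2-[(2S)-2-methoxy-3-[(4-methoxyphenyl)methoxy]propyl]-3-methyl-2-(prop-2-en-1-yl)-4-(3,4,5-trimethoxyphenyl)cyclopentan-1-one | C=CC[C@]1(C[C@H](OC)COCc2ccc(OC)cc2)C(=O)C[C@H](c2cc(OC)c(OC)c(OC)c2)[C@H]1C
F3 | step 9 | 5-hydroxy derivative of F2 (hydroxyl trans to aryl) | C=CC[C@]1(C[C@H](OC)COCc2ccc(OC)cc2)C(=O)[C@@H](O)[C@H](c2cc(OC)c(OC)c(OC)c2)[C@H]1C
F4 | step 9 | 5-methoxy derivative of F2 (methoxy trans to aryl) | C=CC[C@]1(C[C@H](OC)COCc2ccc(OC)cc2)C(=O)[C@@H](OC)[C@H](c2cc(OC)c(OC)c(OC)c2)[C@H]1C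
F5 | step 9 | primary alcohol from F4 (PMB removed) | C=CC[C@]1(C[C@H](OC)CO)C(=O)[C@@H](OC)[C@H](c2cc(OC)c(OC)c(OC)c2)[C@H]1C
F6 | step 9 | keto aldehyde from F5 | C=CC[C@]1(C[C@H](OC)C=O)C(=O)[C@@H](OC)[C@H](c2cc(OC)c(OC)c(OC)c2)[C@H]1C
F7 | step 4 | trimethylsilyl enol ether of 2-[(2S)-2-methoxy-3-[(4-methoxyphenyl)methoxy]propyl]-3-methylcyclopentan-1-one (both epimers at the methyl carbon) | C[Si](C)(C)OC1=C(C[C@H](OC)COCc2ccc(OC)cc2)C(C)CC1
F8 | step 4 | (2S,3S)-2-[(2S)-2-methoxy-3-[(4-methoxyphenyl)methoxy]propyl]-3-methyl-2-(prop-2-en-1-yl)cyclopentan-1-one | C=CC[C@@]1(C[C@H](OC)COCc2ccc(OC)cc2)C(=O)CC[C@@H]1C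
F9 | step 5 | (2R,3R)-5-hydroxy-2-[(2S)-2-methoxy-3-[(4-methoxyphenyl)methoxy]propyl]-3-methyl-2-(prop-2-en-1-yl)cyclopentan-1-one (carbinol epimers) | C=CC[C@]1(C[C@H](OC)COCc2ccc(OC)cc2)C(=O)C(O)C[C@H]1C
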